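**Plan**

1. Retrosynthesis: ring A is cut at its C(CH3)=CH olefin (ring-closing metathesis), then at the vinyl–carbinol bond and the secondary C–Br bond (open-chain chemistry). Ring B's C–Br/C–Cl pair goes back to the olefin of an isoprene Diels–Alder adduct.
2. Forward: ring B is made first by cycloaddition of isoprene to an α-methylene δ-lactone. This temporary ring holds the future C(CH3)= carbon as C=O and the future carbinol carbon as OCH2, and the cycloaddition makes the spiro carbon next to CMe2. Ring A is closed last.
3. The ring-A olefin lies between the spiro carbon and the carbinol carbon and carries no stereocentre. An isopropenyl group on the spiro carbon and a vinyl group on the carbinol carbon are therefore enough to close ring A after all five stereocentres are in place.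
4. Stereochemistry: the spiro centre comes from chiral Lewis acid catalysis. Both ring-B halogen centres are relayed from it through a temporary oxygen bridge from the hemiketal carbon (Br anti to that arm, then Cl with retention on its face).
5. The secondary C–Br centre is set by amine catalysis. The spiro centre cannot control it, because the two faces of ring A differ only in remote ring-B substituents.
6. The carbinol centre is relayed from C–Br by Cornforth/Felkin–Anh reduction in the open chain, which should give the trans bromohydrin; hydride reduction of the ring-A bromo enone would be expected to favour the cis isomer.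

Key step: step 13

Assumption: the sense of induction of the two chiral catalysts (steps 3 and 9) is taken as written; if either favours the other face, its mirror-image catalyst is used.

**Step 1**
Reactants: 1 3,3-dimethylglutaric anhydride
Product: 2 4,4-dimethyloxan-2-one
Conditions: NaBH4, THF, 0 °C → rt; then 6 M HCl, rt
Reagents that add atoms: none
Why: Borohydride reduces one of the two equivalent carbonyl groups of the symmetric anhydride to the alcohol while the carboxylate formed stays inert, and acid closes the δ-lactone (NaBH4 reduction of a cyclic anhydride to a lactone).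

**Step 2**
Reactants: 2 4,4-dimethyloxan-2-one
Product: 4 4,4-dimethyl-3-methylideneoxan-2-one, via sodium formyl-lactone enolate 3 (not isolated)
Conditions: NaH, HCO2Et, Et2O, 0 °C → rt; then (CH2O)n, THF, reflux
Reagents that add atoms: formaldehyde (from paraformaldehyde), C=O
Why: Claisen formylation gives enolate 3, whose aldol with formaldehyde is followed by formyl transfer to oxygen and loss of formate, leaving the exocyclic methylene (α-methylenation of a lactone through its α-formyl enolate).

**Step 3**
Reactants: 4 4,4-dimethyl-3-methylideneoxan-2-one; 5 isoprene (2-methylbuta-1,3-diene)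
Product: 6 (6R)-5,5,9-trimethyl-2-oxaspiro[5.5]undec-8-en-1-one
Conditions: isoprene (5 equiv), (S)-3,3-diphenyl-1-(o-tolyl)tetrahydropyrrolo[1,2-c][1,3,2]oxazaborole·HNTf2 (20 mol %), CH2Cl2, −40 °C
Reagents that add atoms: none
Why: Proposed new method: the cationic chiral boron Lewis acid should bind the lactone carbonyl of the s-cis-locked exocyclic enoate, lower its LUMO and block one face of the methylene group, so that isoprene adds to the open face with para orientation (its C1 joins the CH2 terminus) and the spiro quaternary carbon next to CMe2 is formed as one enantiomer; the closest known reaction type is the chiral-cation-catalysed Diels–Alder reaction of exocyclic enones, α-substituted acroleins and acrylates with isoprene.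

**Step 4**
Reactants: 6 (6R)-5,5,9-trimethyl-2-oxaspiro[5.5]undec-8-en-1-one
Product: 7 (6R)-1,5,5,9-tetramethyl-2-oxaspiro[5.5]undec-8-en-1-ol (anomer mixture, in equilibrium with the δ-hydroxy methyl ketone)
Conditions: CH3Li (1.2 equiv), THF, −78 °C; then H2O
Reagents that add atoms: methyllithium, [Li]C
Why: The hindered lactone carbonyl should take up one methyl group only, because the tetrahedral lithium alkoxide is stable at −78 °C, and the product rests as the cyclic hemiketal (mono-addition of an organolithium to a lactone); the spiro centre is not touched.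

**Step 5**
Reactants: 7 (6R)-1,5,5,9-tetramethyl-2-oxaspiro[5.5]undec-8-en-1-ol
Product: 9 (6R,8S,9S)-8-bromo-1,5,5,9-tetramethyl-2-oxaspiro[5.5]undecane-1,9-diol, via bridged bromoketal 8 (not isolated)
Conditions: N-bromosuccinimide, CH2Cl2, 0 °C; then 1 M HCl, THF, rt
Reagents that add atoms: N-bromosuccinimide, O=C1CCC(=O)N1Br; water, O
Why: Bromonium ions form reversibly on both faces of the ring-B olefin, but only the one remote from the hemiketal arm can be opened, at the tertiary carbon, by the hemiketal oxygen that this arm holds over the ring (intramolecular bromoetherification to a 2-oxabicyclo[2.2.2]octane, as in the α-terpineol to bromocineole cyclization), so the C–Br centre (anti to that arm, syn to the CMe2 arm) and the tertiary C–O centre (on the face of that arm) are both set from the spiro centre in one event, and dilute acid then opens the strained ketal 8.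

**Step 6**
Reactants: 9 (6R,8S,9S)-8-bromo-1,5,5,9-tetramethyl-2-oxaspiro[5.5]undecane-1,9-diol
Product: 10 (6R,8S,9S)-8-bromo-9-chloro-1,5,5,9-tetramethyl-2-oxaspiro[5.5]undecan-1-ol (anomer mixture)
Conditions: SOCl2 (3 equiv), TiCl4 (10 mol %), CH2Cl2, 0 °C; then sat. aq. NaHCO3, THF, rt
Reagents that add atoms: thionyl chloride, O=S(Cl)Cl
Why: The tertiary chlorosulfite should ionize with help from the anti bromine and take chloride back on the face the oxygen leaves (chlorination with retention by internal return, backed by bromonium participation), which puts Cl trans to Br at the tertiary carbon; aqueous work-up restores the hemiketal hydroxyl.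

**Step 7**
Reactants: 10 (6R,8S,9S)-8-bromo-9-chloro-1,5,5,9-tetramethyl-2-oxaspiro[5.5]undecan-1-ol
Product: 11 3-[(1S,3S,4S)-3-bromo-4-chloro-4-methyl-1-(prop-1-en-2-yl)cyclohexyl]-3-methylbutan-1-ol
Conditions: Cp2Ti(μ-CH2)(μ-Cl)AlMe2 (Tebbe reagent, 3 equiv), pyridine, THF–toluene, −40 → 0 °C; then 1 M NaOH
Reagents that add atoms: Tebbe reagent Cp2Ti(μ-CH2)(μ-Cl)AlMe2, C[Al-]1(C)C[Ti](C2C=CC=C2)(C2C=CC=C2)[Cl+]1
Why: The titanium methylidene olefinates the hindered, enolizable methyl ketone that is in equilibrium with the hemiketal under non-basic conditions that should spare the tertiary chloride and the secondary bromide (Tebbe methylenation); the excess reagent allows for the portion consumed by the free hydroxyl, which the basic work-up sets free again.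

**Step 8**
Reactants: 11 3-[(1S,3S,4S)-3-bromo-4-chloro-4-methyl-1-(prop-1-en-2-yl)cyclohexyl]-3-methylbutan-1-ol
Product: 12 3-[(1S,3S,4S)-3-bromo-4-chloro-4-methyl-1-(prop-1-en-2-yl)cyclohexyl]-3-methylbutanal
Conditions: Dess–Martin periodinane, NaHCO3, CH2Cl2, 0 °C → rt
Reagents that add atoms: none
Why: Buffered hypervalent-iodine oxidation takes the primary alcohol to the aldehyde without touching the alkene or the halides (Dess–Martin oxidation).

**Step 9**
Reactants: 12 3-[(1S,3S,4S)-3-bromo-4-chloro-4-methyl-1-(prop-1-en-2-yl)cyclohexyl]-3-methylbutanal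
Product: 13 (2S)-2-bromo-3-[(1S,3S,4S)-3-bromo-4-chloro-4-methyl-1-(prop-1-en-2-yl)cyclohexyl]-3-methylbutanal
Conditions: (2R,5R)-2,5-diphenylpyrrolidine (20 mol %), PhCO2H (20 mol %), 4,4-dibromo-2,6-di-tert-butylcyclohexa-2,5-dienone (1.1 equiv), H2O (2 equiv), CH2Cl2–pentane, −40 °C; used crude
Reagents that add atoms: 4,4-dibromo-2,6-di-tert-butylcyclohexa-2,5-dien-1-one, CC(C)(C)C1=CC(Br)(Br)C=C(C(C)(C)C)C1=O
Why: The amine forms the E-enamine of the aldehyde and its two phenyl groups shield one face, so that Br+ from the dienone should enter on the other (organocatalytic enantioselective α-bromination of an aldehyde); catalyst control is required here because the substrate itself offers no usable bias at this carbon.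

**Step 10**
Reactants: 13 (2S)-2-bromo-3-[(1S,3S,4S)-3-bromo-4-chloro-4-methyl-1-(prop-1-en-2-yl)cyclohexyl]-3-methylbutanal
Product: 14 (3RS,4S)-4-bromo-5-[(1S,3S,4S)-3-bromo-4-chloro-4-methyl-1-(prop-1-en-2-yl)cyclohexyl]-5-methylhex-1-en-3-ol
Conditions: CH2=CHMgBr, THF, −78 °C; AcOH–THF quench at −78 °C
Reagents that add atoms: vinylmagnesium bromide, C=C[Mg]Br
Why: The Grignard reagent adds to the α-bromo aldehyde at −78 °C faster than it enolizes it (1,2-addition), the cold acid quench prevents epoxide closure, and the configuration of the new carbinol centre does not matter because step 11 removes it.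

**Step 11**
Reactants: 14 (3RS,4S)-4-bromo-5-[(1S,3S,4S)-3-bromo-4-chloro-4-methyl-1-(prop-1-en-2-yl)cyclohexyl]-5-methylhex-1-en-3-ol
Product: 15 (4S)-4-bromo-5-[(1S,3S,4S)-3-bromo-4-chloro-4-methyl-1-(prop-1-en-2-yl)cyclohexyl]-5-methylhex-1-en-3-one
Conditions: Dess–Martin periodinane, NaHCO3, CH2Cl2, 0 °C
Reagents that add atoms: none
Why: Neutral, buffered oxidation gives the α'-bromo vinyl ketone (Dess–Martin oxidation), and the C–Br centre should hold because its hydrogen sits next to a quaternary carbon and is slow to enolize.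

**Step 12**
Reactants: 15 (4S)-4-bromo-5-[(1S,3S,4S)-3-bromo-4-chloro-4-methyl-1-(prop-1-en-2-yl)cyclohexyl]-5-methylhex-1-en-3-one
Product: 16 (3S,4S)-4-bromo-5-[(1S,3S,4S)-3-bromo-4-chloro-4-methyl-1-(prop-1-en-2-yl)cyclohexyl]-5-methylhex-1-en-3-ol
Conditions: NaBH4, CeCl3·7H2O, MeOH, −78 °C
Reagents that add atoms: none
Why: In the Cornforth/polar Felkin–Anh transition state of this 1,2-reduction (Luche reduction) the C–Br bond lies anti to the incoming hydride, which passes the α-hydrogen and not the quaternary carbon, so the syn (3S,4S) bromohydrin should form, and this is the trans relationship in the ring to be closed.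

**Step 13**
Reactants: 16 (3S,4S)-4-bromo-5-[(1S,3S,4S)-3-bromo-4-chloro-4-methyl-1-(prop-1-en-2-yl)cyclohexyl]-5-methylhex-1-en-3-ol
Product: 17 (3S,4S,6S,8S,9S)-4,8-dibromo-9-chloro-1,5,5,9-tetramethylspiro[5.5]undec-1-en-3-ol (target)
Conditions: second-generation Hoveyda–Grubbs catalyst RuCl2(H2IMes)(=CH-C6H4-2-OiPr) (10 mol %), 1,4-benzoquinone (10 mol %), toluene, 60 °C
Reagents that add atoms: none
Why: The ruthenium carbene should load onto the monosubstituted vinyl group of the allylic alcohol, add across the isopropenyl group on the spiro carbon through a metallacyclobutane, and release ethene together with the ring-A olefin (ring-closing olefin metathesis, closest precedent the closure of trisubstituted cyclohexenes from a 1,1-disubstituted and a monosubstituted alkene). Ring A closes as a six-membered carbocycle at the more hindered alkene, the intramolecular partner, and loss of ethene drives the closure. No stereocentre is formed, and none of the five existing ones is involved in the bond changes. The step needs only site selectivity and functional-group tolerance: there are exactly two alkenes, and the ruthenium carbene tolerates the free hydroxyl, the secondary bromides and the tertiary chloride. Benzoquinone should suppress ruthenium hydride isomerization of the allylic alcohol to a ketone. The gem-dimethyl carbon and the quaternary spiro carbon hold the two alkenes close together, which should offset the hindrance of the isopropenyl group.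

**Compound list**

1 | 3,3-dimethylglutaric anhydride | O=C1CC(C)(C)CC(=O)O1 | starting material
2 | 4,4-dimethyloxan-2-one | O=C1CC(C)(C)CCO1 | intermediate
3 | sodium (4,4-dimethyl-2-oxooxan-3-ylidene)methanolate | [Na+].[O-]C=C1C(=O)OCCC1(C)C | intermediate
4 | 4,4-dimethyl-3-methylideneoxan-2-one | C=C1C(=O)OCCC1(C)C | intermediate
5 | isoprene | C=CC(C)=C | starting material
6 | (6R)-5,5,9-trimethyl-2-oxaspiro[5.5]undec-8-en-1-one | O=C1OCCC(C)(C)[C@@]12CC=C(C)CC2 | intermediate
7 | (6R)-1,5,5,9-tetramethyl-2-oxaspiro[5.5]undec-8-en-1-ol, anomer mixture | CC1(O)OCCC(C)(C)[C@@]12CC=C(C)CC2 | intermediate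
8 | bridged bromoketal: the ketal carbon carries CH3, the oxane oxygen and a second oxygen bridging to the methyl-bearing carbon of ring B; Br on the next ring-B carbon, anti to that oxygen; epimers at the ketal carbon | CC12OCCC(C)(C)[C@]13CC[C@](C)(O2)[C@@H](Br)C3 | intermediate
9 | (6R,8S,9S)-8-bromo-1,5,5,9-tetramethyl-2-oxaspiro[5.5]undecane-1,9-diol, anomer mixture | CC1(O)OCCC(C)(C)[C@]12CC[C@](C)(O)[C@@H](Br)C2 | intermediate
10 | (6R,8S,9S)-8-bromo-9-chloro-1,5,5,9-tetramethyl-2-oxaspiro[5.5]undecan-1-ol, anomer mixture | CC1(O)OCCC(C)(C)[C@]12CC[C@](C)(Cl)[C@@H](Br)C2 | intermediate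
11 | 3-[(1S,3S,4S)-3-bromo-4-chloro-4-methyl-1-(prop-1-en-2-yl)cyclohexyl]-3-methylbutan-1-ol | OCCC(C)(C)[C@@]1(C(C)=C)CC[C@](C)(Cl)[C@@H](Br)C1 | intermediate
12 | 3-[(1S,3S,4S)-3-bromo-4-chloro-4-methyl-1-(prop-1-en-2-yl)cyclohexyl]-3-methylbutanal | O=CCC(C)(C)[C@@]1(C(C)=C)CC[C@](C)(Cl)[C@@H](Br)C1 | intermediate
13 | (2S)-2-bromo-3-[(1S,3S,4S)-3-bromo-4-chloro-4-methyl-1-(prop-1-en-2-yl)cyclohexyl]-3-methylbutanal | O=C[C@@H](Br)C(C)(C)[C@@]1(C(C)=C)CC[C@](C)(Cl)[C@@H](Br)C1 | intermediate
14 | (3RS,4S)-4-bromo-5-[(1S,3S,4S)-3-bromo-4-chloro-4-methyl-1-(prop-1-en-2-yl)cyclohexyl]-5-methylhex-1-en-3-ol | C=CC(O)[C@@H](Br)C(C)(C)[C@@]1(C(C)=C)CC[C@](C)(Cl)[C@@H](Br)C1 | intermediate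
15 | (4S)-4-bromo-5-[(1S,3S,4S)-3-bromo-4-chloro-4-methyl-1-(prop-1-en-2-yl)cyclohexyl]-5-methylhex-1-en-3-one | C=CC(=O)[C@@H](Br)C(C)(C)[C@@]1(C(C)=C)CC[C@](C)(Cl)[C@@H](Br)C1 | intermediate
16 | (3S,4S)-4-bromo-5-[(1S,3S,4S)-3-bromo-4-chloro-4-methyl-1-(prop-1-en-2-yl)cyclohexyl]-5-methylhex-1-en-3-ol | C=C[C@H](O)[C@@H](Br)C(C)(C)[C@@]1(C(C)=C)CC[C@](C)(Cl)[C@@H](Br)C1 | intermediate
17 | (3S,4S,6S,8S,9S)-4,8-dibromo-9-chloro-1,5,5,9-tetramethylspiro[5.5]undec-1-en-3-ol | CC1=C[C@H](O)[C@@H](Br)C(C)(C)[C@]12CC[C@](C)(Cl)[C@@H](Br)C2 | target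

**Step count and risks**

Total steps: 13. Longest linear sequence: 13 steps (1 to 17).

Step 3 is the riskiest, because it is the proposed new method. The hindered exocyclic enoate may react too slowly with the catalyst-bound Lewis acid at low temperature, and the two faces of the methylene group may be poorly distinguished. The fallback replaces catalysis by resolution. It sets out from 4 and 5: a Diels–Alder reaction promoted by EtAlCl2 in CH2Cl2 should give racemic 5,5,9-trimethyl-2-oxaspiro[5.5]undec-8-en-1-one F1. Opening with (S)-1-phenylethanamine and AlMe3 in toluene gives two diastereomeric hydroxy amides, from which (1R)-1-(4-hydroxy-2-methylbutan-2-yl)-4-methyl-N-[(1S)-1-phenylethyl]cyclohex-3-ene-1-carboxamide F2 is separated by crystallization or chromatography. Heating F2 with TsOH in toluene closes the lactone again and returns to the route at 6.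

Step 6 is next. Ionization at the tertiary carbon may lose regiocontrol (chloride entering at the secondary carbon of the bromonium ion with bromine migration) or lead to elimination, and the open-chain primary alcohol may be chlorinated. The fallback moves the tether from the hemiketal to the carboxylate and sets out from 6. Saponification with LiOH followed by N-bromosuccinimide and NaHCO3 should give the bridged bromolactone 6-bromo-4-(4-hydroxy-2-methylbutan-2-yl)-1-methyl-2-oxabicyclo[2.2.2]octan-3-one F3, with Br anti to the lactone oxygen. HCl gas in CH2Cl2 at −40 °C then cleaves the tertiary alkyl–oxygen bond with bromine participation; chloride enters with retention and the freed acid closes onto the primary alcohol, giving (6R,8S,9S)-8-bromo-9-chloro-5,5,9-trimethyl-2-oxaspiro[5.5]undecan-1-one F4. CH3Li at −78 °C then returns to the route at 10.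

Step 9 is third. Enamine formation and turnover may be slow at an aldehyde whose α-carbon is attached to a quaternary carbon that is itself joined to a second quaternary carbon, and the α-bromo aldehyde may lose configuration before it is used. The fallback replaces amine catalysis by an oxazolidinone auxiliary and sets out from 12. Pinnick oxidation (NaClO2, NaH2PO4, 2-methylbut-2-ene) gives 3-[(1S,3S,4S)-3-bromo-4-chloro-4-methyl-1-(prop-1-en-2-yl)cyclohexyl]-3-methylbutanoic acid F5. Its pivaloyl mixed anhydride acylates lithiated (S)-4-benzyloxazolidin-2-one to the imide (4S)-4-benzyl-3-{3-[(1S,3S,4S)-3-bromo-4-chloro-4-methyl-1-(prop-1-en-2-yl)cyclohexyl]-3-methylbutanoyl}-1,3-oxazolidin-2-one F6. The boron enolate (Bu2BOTf, iPr2NEt) with N-bromosuccinimide should give the (2S)-bromo imide (4S)-4-benzyl-3-{(2S)-2-bromo-3-[(1S,3S,4S)-3-bromo-4-chloro-4-methyl-1-(prop-1-en-2-yl)cyclohexyl]-3-methylbutanoyl}-1,3-oxazolidin-2-one F7. LiBH4 removes the auxiliary to give (2S)-2-bromo-3-[(1S,3S,4S)-3-bromo-4-chloro-4-methyl-1-(prop-1-en-2-yl)cyclohexyl]-3-methylbutan-1-ol F8, and Dess–Martin oxidation returns to the route at 13.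

**Further compounds**

F1 | step 3 | racemic 5,5,9-trimethyl-2-oxaspiro[5.5]undec-8-en-1-one | O=C1OCCC(C)(C)C12CC=C(C)CC2
F2 | step 3 | (1R)-1-(4-hydroxy-2-methylbutan-2-yl)-4-methyl-N-[(1S)-1-phenylethyl]cyclohex-3-ene-1-carboxamide | OCCC(C)(C)[C@]1(C(=O)N[C@@H](C)c2ccccc2)CC=C(C)CC1
F3 | step 6 | 6-bromo-4-(4-hydroxy-2-methylbutan-2-yl)-1-methyl-2-oxabicyclo[2.2.2]octan-3-one (Br anti to the lactone oxygen) | OCCC(C)(C)[C@]12CC[C@](C)(OC1=O)[C@@H](Br)C2
F4 | step 6 | (6R,8S,9S)-8-bromo-9-chloro-5,5,9-trimethyl-2-oxaspiro[5.5]undecan-1-one | O=C1OCCC(C)(C)[C@]12CC[C@](C)(Cl)[C@@H](Br)C2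
F5 | step 9 | 3-[(1S,3S,4S)-3-bromo-4-chloro-4-methyl-1-(prop-1-en-2-yl)cyclohexyl]-3-methylbutanoic acid | OC(=O)CC(C)(C)[C@@]1(C(C)=C)CC[C@](C)(Cl)[C@@H](Br)C1
F6 | step 9 | (4S)-4-benzyl-3-{3-[(1S,3S,4S)-3-bromo-4-chloro-4-methyl-1-(prop-1-en-2-yl)cyclohexyl]-3-methylbutanoyl}-1,3-oxazolidin-2-one | O=C(CC(C)(C)[C@@]1(C(C)=C)CC[C@](C)(Cl)[C@@H](Br)C1)N1[C@@H](Cc2ccccc2)COC1=O
F7 | step 9 | (4S)-4-benzyl-3-{(2S)-2-bromo-3-[(1S,3S,4S)-3-bromo-4-chloro-4-methyl-1-(prop-1-en-2-yl)cyclohexyl]-3-methylbutanoyl}-1,3-oxazolidin-2-one | O=C([C@@H](Br)C(C)(C)[C@@]1(C(C)=C)CC[C@](C)(Cl)[C@@H](Br)C1)N1[C@@H](Cc2ccccc2)COC1=O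
F8 | step 9 | (2S)-2-bromo-3-[(1S,3S,4S)-3-bromo-4-chloro-4-methyl-1-(prop-1-en-2-yl)cyclohexyl]-3-methylbutan-1-ol | OC[C@@H](Br)C(C)(C)[C@@]1(C(C)=C)CC[C@](C)(Cl)[C@@H](Br)C1
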